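Everything rests on one disconnection: the cyclohexane is closed by a bromonium-triggered cation–olefin cyclisation of an acyclic trienyl acetate. The target invites this because its secondary bromide at C5 sits beside the quaternary C4, which is bonded to the alkene carbon C3 of the cyclohexene ring, while the side chain ends in the C2′ chloride. In one operation, bromine adds to the prenyl alkene, the diene methylene closes the ring and chloride caps the allyl cation, forming C5–Br, C3–C4, C2′–Cl and the C5 stereocentre. The precursor is the (R)-acetate of a myrcene-type dienyl carbinol, made by asymmetric dienyl transfer to 4-methylpent-3-enal. Four reagent-controlled steps then shift the alkene into the ring and place bromine at C1′.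

Key step: step 4

Remark: atom labels follow the target in the discussion of every compound (ring C1–C6 with C1 the acetoxy carbon, side chain C1′–C2′); the target is (1R,5S,1′S) with C1–OAc and C5–Br cis, and 2-chlorobuta-1,3-diene and (−)-B-methoxydiisopinocampheylborane are taken as purchasable.

Step 1
Reactants: 1 4-methylpent-3-en-1-ol
Product: 2 4-methylpent-3-enal
Conditions: Dess–Martin periodinane, pyridine, CH2Cl2, 0 °C → rt; solution used at once
Reagents that add atoms: none
Why: Dess–Martin oxidation of a primary alcohol stops at the aldehyde, and the buffered, non-basic medium should keep the β,γ-alkene from moving into conjugation; no stereocentre is formed.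

Step 2
Reactants: 2 4-methylpent-3-enal; 3 2-chlorobuta-1,3-diene; 4 (−)-B-methoxydiisopinocampheylborane
Product: 8 (4R)-7-methyl-3-methylideneocta-1,6-dien-4-ol, via buta-1,3-dien-2-ylmagnesium chloride 5 (not isolated), via buta-2,3-dienyl(diisopinocampheyl)borane 6 (not isolated), via diisopinocampheylborinate ester 7 (not isolated)
Conditions: chlorodiene, Mg, ZnCl2 (catalytic), THF, reflux; (−)-Ipc2BOMe, Et2O, −78 → 0 °C; aldehyde, −78 °C; then NaOH, H2O2, 0 °C → rt
Reagents that add atoms: none
Why: Brown allylboration in its homoallenyl form: the dienyl Grignard reagent and the methoxyborane give, directly or after a 1,3-boron shift, the buta-2,3-dienylborane 6, which adds to the aldehyde through a closed chair (Zimmerman–Traxler) transition state with allylic transposition so that the central allene carbon bonds to the carbonyl carbon, and the isopinocampheyl groups from (+)-α-pinene should direct this to the si face, as in the parent allylation, to set the carbinol centre (future C1) as R.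

Step 3
Reactants: 8 (4R)-7-methyl-3-methylideneocta-1,6-dien-4-ol
Product: 9 (4R)-7-methyl-3-methylideneocta-1,6-dien-4-yl acetate
Conditions: Ac2O, pyridine, 4-(dimethylamino)pyridine (catalytic), CH2Cl2, 0 °C → rt
Reagents that add atoms: acetic anhydride, CC(=O)OC(C)=O
Why: Amine-catalysed acylation of the secondary alcohol gives the ester that is both the acetate of the target and the internal cation trap of step 4, and it leaves the carbinol centre untouched.

Step 4
Reactants: 9 (4R)-7-methyl-3-methylideneocta-1,6-dien-4-yl acetate
Product: 11 (1R,5S)-5-bromo-2-[(E)-2-chloroethylidene]-4,4-dimethylcyclohexyl acetate, via acetoxonium bromopentachloroantimonate 10 (not isolated)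
Conditions: Et2SBr·SbCl5Br (1.0 equiv), MeNO2, −25 °C; then Et4NCl (5 equiv), −25 °C → rt
Reagents that add atoms: bromodiethylsulfonium bromopentachloroantimonate, CC[S+](Br)CC.Cl[Sb-](Cl)(Cl)(Cl)(Cl)Br; tetraethylammonium chloride, CC[N+](CC)(CC)CC.[Cl-]
Why: Proposed new method: the sulfonium salt transfers Br+ reversibly to the electron-rich prenyl alkene (future C4 and C5; the diene is deactivated by the allylic acetoxy group), the diene CH2 opens the bromonium ion at its tertiary carbon anti to bromine, making C3–C4 and an allyl cation over C2, C1′ and C2′, which the neighbouring ester carbonyl holds as the cis-fused acetoxonium ion 10. Chloride is added only when the bromonium donor is spent, so that no bromochlorination of an alkene can compete, and it should reopen 10 by ionisation and bond to the primary terminus C2′. The closest known reactions are bromonium-induced polyene cyclisation with Et2SBr·SbCl5Br and halide opening of Woodward–Prévost acetoxonium ions; a diene terminus relayed to an allylic chloride has not been shown. The ring closes in a 6-endo-trig mode through a chair in which both carbons of the bromonium alkene and both carbons of the attacking C=CH2 unit become ring atoms. C5 is set by anti addition across the prenyl alkene with bromine equatorial, and its sense by the C1 centre, whose acetoxy group lies equatorial in the same chair, so that 1R should give 5S with C1–OAc and C5–Br cis. The step needs bromination of the prenyl alkene before the diene, cis C1/C5 induction and E-selective chloride delivery to C2′; these rest on the higher substitution of the prenyl alkene, on reversible bromonium transfer letting the lower chair win, and on reversible ionisation of the allylic chloride toward the less strained E isomer.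

Step 5
Reactants: 11 (1R,5S)-5-bromo-2-[(E)-2-chloroethylidene]-4,4-dimethylcyclohexyl acetate
Product: 13 (1R,5S)-5-bromo-2-[(1S)-2-chloro-1-hydroxyethyl]-4,4-dimethylcyclohex-2-en-1-yl acetate, via allylic hydroperoxide 12 (not isolated)
Conditions: O2, 5,10,15,20-tetraphenylporphyrin (catalytic), visible light, CH2Cl2, 0 °C; then PPh3, 0 °C
Reagents that add atoms: dioxygen, O=O
Why: Schenck ene reaction followed by phosphine reduction: singlet oxygen bonds to C1′ and takes the axial H3 from the same face, on the more crowded side of the alkene and away from the hydrogens geminal to chlorine and acetoxy, which moves the alkene to C2=C3 without any cation that the ester could trap; attack opposite the axial C4 methyl should give mainly 1′S, a centre that step 6 erases.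

Step 6
Reactants: 13 (1R,5S)-5-bromo-2-[(1S)-2-chloro-1-hydroxyethyl]-4,4-dimethylcyclohex-2-en-1-yl acetate
Product: 14 (1R,5S)-5-bromo-2-(chloroacetyl)-4,4-dimethylcyclohex-2-en-1-yl acetate
Conditions: Dess–Martin periodinane, CH2Cl2, 0 °C → rt
Reagents that add atoms: none
Why: Dess–Martin oxidation of a secondary allylic alcohol to the enone under neutral conditions that leave the acetate and both halides alone; C1′ becomes planar, so either epimer of 13 serves.

Step 7
Reactants: 14 (1R,5S)-5-bromo-2-(chloroacetyl)-4,4-dimethylcyclohex-2-en-1-yl acetate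
Product: 15 (1R,5S)-5-bromo-2-[(1R)-2-chloro-1-hydroxyethyl]-4,4-dimethylcyclohex-2-en-1-yl acetate
Conditions: (R)-Me-CBS oxazaborolidine [(3aR)-1-methyl-3,3-diphenyltetrahydro-1H,3H-pyrrolo[1,2-c][1,3,2]oxazaborole] (0.2 equiv), BH3·SMe2, THF, −30 °C; then MeOH
Reagents that add atoms: none
Why: Corey–Bakshi–Shibata reduction gives 1,2-reduction of the enone, and with the cyclohexenyl group as the large and chloromethyl as the small substituent the (R)-catalyst should deliver hydride to the face that gives the 1′R carbinol, by reagent control as with aryl chloromethyl ketones.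

Step 8
Reactants: 15 (1R,5S)-5-bromo-2-[(1R)-2-chloro-1-hydroxyethyl]-4,4-dimethylcyclohex-2-en-1-yl acetate
Product: 16 (1R,5S)-5-bromo-2-[(1S)-1-bromo-2-chloroethyl]-4,4-dimethylcyclohex-2-en-1-yl acetate
Conditions: CBr4, PPh3, CH2Cl2, 0 °C
Reagents that add atoms: carbon tetrabromide, BrC(Br)(Br)Br
Why: Appel reaction: bromide displaces the alkoxyphosphonium group in an SN2 step with inversion, turning 1′R–OH into 1′S–Br, while the hindered C3 terminus next to the quaternary carbon and the β-chlorine should disfavour SN2′ and SN1 escape.

Compound list
1 | 4-methylpent-3-en-1-ol | CC(C)=CCCO | starting material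
2 | 4-methylpent-3-enal | CC(C)=CCC=O | intermediate
3 | 2-chlorobuta-1,3-diene | C=CC(Cl)=C | starting material
4 | (−)-B-methoxydiisopinocampheylborane, methoxybis[(1R,2S,3R,5R)-2,6,6-trimethylbicyclo[3.1.1]heptan-3-yl]borane | COB([C@@H]1C[C@@H]2C[C@H]([C@H]1C)C2(C)C)[C@@H]1C[C@@H]2C[C@H]([C@H]1C)C2(C)C | starting material
5 | buta-1,3-dien-2-ylmagnesium chloride | C=CC(=C)[Mg]Cl | intermediate
6 | (buta-2,3-dien-1-yl)bis[(1R,2S,3R,5R)-2,6,6-trimethylbicyclo[3.1.1]heptan-3-yl]borane | C=C=CCB([C@@H]1C[C@@H]2C[C@H]([C@H]1C)C2(C)C)[C@@H]1C[C@@H]2C[C@H]([C@H]1C)C2(C)C | intermediate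
7 | (4R)-7-methyl-3-methylideneocta-1,6-dien-4-yl bis[(1R,2S,3R,5R)-2,6,6-trimethylbicyclo[3.1.1]heptan-3-yl]borinate | CC(C)=CC[C@@H](OB([C@@H]1C[C@@H]2C[C@H]([C@H]1C)C2(C)C)[C@@H]1C[C@@H]2C[C@H]([C@H]1C)C2(C)C)C(=C)C=C | intermediate
8 | (4R)-7-methyl-3-methylideneocta-1,6-dien-4-ol | O[C@H](CC=C(C)C)C(=C)C=C | intermediate
9 | (4R)-7-methyl-3-methylideneocta-1,6-dien-4-yl acetate | CC(=O)O[C@H](CC=C(C)C)C(=C)C=C | intermediate
10 | cis-fused acetoxonium salt: 2-methyl-1,3-dioxolan-2-ylium ring across O–C1 and O–C2 of the new cyclohexane, ethenyl on C2, bromine on C5 (1R,2R,5S), bromopentachloroantimonate counter-ion | CC1=[O+][C@@]2(C=C)CC(C)(C)[C@@H](Br)C[C@H]2O1.Cl[Sb-](Cl)(Cl)(Cl)(Cl)Br | intermediate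
11 | (1R,5S)-5-bromo-2-[(E)-2-chloroethylidene]-4,4-dimethylcyclohexyl acetate | ClC/C=C1\CC(C)(C)[C@@H](Br)C[C@H]1OC(C)=O | intermediate
12 | (1R,5S)-5-bromo-2-[(1S)-2-chloro-1-hydroperoxyethyl]-4,4-dimethylcyclohex-2-en-1-yl acetate | CC(=O)O[C@@H]1C[C@H](Br)C(C)(C)C=C1[C@H](OO)CCl | intermediate
13 | (1R,5S)-5-bromo-2-[(1S)-2-chloro-1-hydroxyethyl]-4,4-dimethylcyclohex-2-en-1-yl acetate | CC(=O)O[C@@H]1C[C@H](Br)C(C)(C)C=C1[C@H](O)CCl | intermediate
14 | (1R,5S)-5-bromo-2-(chloroacetyl)-4,4-dimethylcyclohex-2-en-1-yl acetate | CC(=O)O[C@@H]1C[C@H](Br)C(C)(C)C=C1C(=O)CCl | intermediate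
15 | (1R,5S)-5-bromo-2-[(1R)-2-chloro-1-hydroxyethyl]-4,4-dimethylcyclohex-2-en-1-yl acetate | CC(=O)O[C@@H]1C[C@H](Br)C(C)(C)C=C1[C@@H](O)CCl | intermediate
16 | (1R,5S)-5-bromo-2-[(1S)-1-bromo-2-chloroethyl]-4,4-dimethylcyclohex-2-en-1-yl acetate | CC(=O)O[C@@H]1C[C@H](Br)C(C)(C)C=C1[C@H](Br)CCl | target

Total step count: 8. Longest linear sequence: 8 steps (1 → 2 → 8 → 9 → 11 → 13 → 14 → 15 → 16); the chlorodiene and the chiral borane enter in step 2.

Steps most likely to fail

1. Step 4. The allyl cation may be intercepted before chloride reaches C2′ (proton loss to a diene, halide return at the tertiary carbon, hydrolysis of the acetoxonium ion), the diene may react through the rotamer that leads to the Z chloride, or the chair may carry the acetoxy group axial and erode the C1/C5 relationship. The fallback uses known chemistry, sets out from 9 and returns at 11. The cascade is stopped at the oxygen-trapped stage, the established way of ending a bromonium polyene cyclisation with an internal ester carbonyl. Quenching 10 with aqueous NaHCO3 gives, by Woodward-type hydrolysis, (1R,2R,5S)-5-bromo-2-ethenyl-2-hydroxy-4,4-dimethylcyclohexyl acetate F1. SOCl2 in Et2O then converts this tertiary vinyl carbinol into the primary allylic chloride with allylic transposition (SNi′), which is 11.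

2. Step 5. The ene reaction may be slow or misdirected, because the alkene carries an electron-withdrawing group on each side and hydrogen could also be taken from C1 or C2′. The fallback sets out from 11 and returns at 16, bypassing steps 6 to 8, and replaces the pericyclic oxygenation by an ionic bromination that uses the neighbouring ester. N-Bromosuccinimide in wet MeCN forms the bromonium ion, the C1 acetoxy group opens it at C2 from its own face, and water hydrolyses the resulting acetoxonium ion to (1R,2S,5S)-5-bromo-2-[(1S)-1-bromo-2-chloroethyl]-2-hydroxy-4,4-dimethylcyclohexyl acetate F2. Bromine then sits on C1′ anti to the acetoxy-bearing face, which is the target configuration. Burgess dehydration of the tertiary alcohol, a syn elimination for which only the equatorial H3 and H1′ are in reach, would then give 16; elimination into the side chain is the weak point of this variant.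

3. Step 2. Enantiomeric purity or coupling site may be lost through a low facial preference of the dienyl-transfer reagent, boron resting on the diene carbon instead of the allenylmethyl position, or isomerisation of 2 to the conjugated enal. The fallback sets out from 2 and returns at 8. An indium-mediated Barbier reaction of 2 with 1,4-dibromobut-2-yne (In powder, THF/H2O), a known route to buta-1,3-dien-2-yl carbinols, gives racemic 7-methyl-3-methylideneocta-1,6-dien-4-ol F3. Sharpless kinetic resolution (Ti(OiPr)4, diisopropyl L-(+)-tartrate, tert-butyl hydroperoxide, CH2Cl2, −20 °C) should epoxidise the S enantiomer to (1S)-1-[(2R)-2-ethenyloxiran-2-yl]-4-methylpent-3-en-1-ol F4 and leave the (R)-alcohol 8.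

Further compounds
F1 | step 4 | (1R,2R,5S)-5-bromo-2-ethenyl-2-hydroxy-4,4-dimethylcyclohexyl acetate | CC(=O)O[C@@H]1C[C@H](Br)C(C)(C)C[C@@]1(O)C=C
F2 | step 5 | (1R,2S,5S)-5-bromo-2-[(1S)-1-bromo-2-chloroethyl]-2-hydroxy-4,4-dimethylcyclohexyl acetate | CC(=O)O[C@@H]1C[C@H](Br)C(C)(C)C[C@@]1(O)[C@H](Br)CCl
F3 | step 2 | rac-7-methyl-3-methylideneocta-1,6-dien-4-ol | OC(CC=C(C)C)C(=C)C=C
F4 | step 2 | (1S)-1-[(2R)-2-ethenyloxiran-2-yl]-4-methylpent-3-en-1-ol | O[C@@H](CC=C(C)C)[C@@]1(C=C)CO1
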